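**Plan**

Numbering: the heptanoid chain runs from C1 (the oxane carbon carrying the guaiacyl ring) to C7 (the CH2 of the 4-hydroxyphenyl arm); the ring oxygen O5 links C1 and C5, so the oxane is O5–C1–C2–C3–C4–C5.
Enabling feature: C1 is at once benzylic to the 3,4-dioxygenated benzene ring and bonded to O5, so the CH2 of a vanillyl ether on O5 can be oxidised to an oxocarbenium ion exactly where the ring must close.
Retrosynthetic cuts, in order: C3–H (alcohol to ketone) and the three O-protecting groups; C1–C2 (oxane opened to an enol acetate with an O5 vanillyl ether); C3–OAc (back to a terminal alkyne); C7–aryl (terminal epoxide plus aryl Grignard reagent); O5–C1 (Williamson); C4–C5 (allenylzinc plus glyceraldehyde).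
Forward: the open chain is assembled first (C5–C7 from D-mannitol, C2–C4 from propargyl bromide, C1 with its guaiacyl ring placed on O5, then the aryl group on C7); the only ring, the oxane, closes last by oxidative C1–C2 bond formation, followed by reduction and deprotection.
Stereochemistry: C6 comes from D-mannitol; C5 from Felkin–Anh (anti) propargylation; C1 from the chair transition state of the cyclisation (cis to C5); C3 from axial hydride delivery to the ketone (equatorial OH).

Key step: step 10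

Remark: the target is read as (2R,4R,6S)-2-(4-hydroxy-3-methoxyphenyl)-6-[(1R)-1-hydroxy-2-(4-hydroxyphenyl)ethyl]oxan-4-ol, that is, all three ring substituents cis (equatorial) and the C5 and C6 oxygens anti; the diacetonide of D-mannitol, O-benzylvanillyl alcohol and the silyl ether of 4-bromophenol are taken as purchased (TBS = tert-butyldimethylsilyl, Bn = benzyl).

**Route**

Step 1
Reactants: 1 1,2:5,6-di-O-isopropylidene-D-mannitol
Product: 2 (4R)-2,2-dimethyl-1,3-dioxolane-4-carbaldehyde [(R)-glyceraldehyde acetonide]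
Conditions: NaIO4, sat. aq. NaHCO3, CH2Cl2, rt; used at once
Reagents that add atoms: none
Why: Periodate glycol cleavage (Malaprade reaction) of the central diol should give two equivalents of the aldehyde without touching the dioxolane stereocenter, which becomes C6.

Step 2
Reactants: 2 (R)-glyceraldehyde acetonide; 3 propargyl bromide (3-bromoprop-1-yne)
Product: 5 (1S)-1-[(4R)-2,2-dimethyl-1,3-dioxolan-4-yl]but-3-yn-1-ol, via allenylzinc bromide 4 (not isolated)
Conditions: Zn dust, DMF/Et2O (1:1), 0 °C to rt; aq. NH4Cl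
Reagents that add atoms: none
Why: In this Barbier-type zinc propargylation the allenylzinc species should add through a cyclic SE2' transition state to give the homopropargylic alcohol, and Felkin–Anh attack anti to the dioxolane C–O bond in the coordinating solvent should set C5 as (S), anti to C6.

Step 3
Reactants: 6 4-(benzyloxy)-3-methoxybenzyl alcohol
Product: 7 4-(benzyloxy)-3-methoxybenzyl chloride
Conditions: SOCl2, CH2Cl2, 0 °C to rt; used crude
Reagents that add atoms: thionyl chloride, O=S(Cl)Cl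
Why: Chlorodehydroxylation of an electron-rich benzylic alcohol through its chlorosulfite is fast and leaves the aryl benzyl ether alone.

Step 4
Reactants: 5 (1S)-1-[(4R)-2,2-dimethyl-1,3-dioxolan-4-yl]but-3-yn-1-ol; 7 4-(benzyloxy)-3-methoxybenzyl chloride
Product: 8 (4R)-4-[(1S)-1-{[4-(benzyloxy)-3-methoxybenzyl]oxy}but-3-yn-1-yl]-2,2-dimethyl-1,3-dioxolane
Conditions: NaH, Bu4NI (cat.), THF/DMF, 0 °C to rt
Reagents that add atoms: none
Why: Williamson etherification of the sodium alkoxide with the activated benzylic chloride (iodide catalysis) should place C1 and its guaiacyl ring on O5 without affecting either stereocenter.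

Step 5
Reactants: 8 (4R)-4-[(1S)-1-{[4-(benzyloxy)-3-methoxybenzyl]oxy}but-3-yn-1-yl]-2,2-dimethyl-1,3-dioxolane
Product: 9 (2R,3S)-3-{[4-(benzyloxy)-3-methoxybenzyl]oxy}hex-5-yne-1,2-diol
Conditions: AcOH/H2O (4:1), 40 °C
Reagents that add atoms: none
Why: Acid-catalysed acetal hydrolysis in aqueous acetic acid should free the C6/C7 diol while the dialkoxybenzyl ether and the alkyne remain intact.

Step 6
Reactants: 9 (2R,3S)-3-{[4-(benzyloxy)-3-methoxybenzyl]oxy}hex-5-yne-1,2-diol
Product: 11 (2R)-2-[(1S)-1-{[4-(benzyloxy)-3-methoxybenzyl]oxy}but-3-yn-1-yl]oxirane, via primary monotosylate 10 (not isolated)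
Conditions: TsCl, Et3N, Bu2SnO (cat.), CH2Cl2, rt; then K2CO3, MeOH, 0 °C to rt
Reagents that add atoms: none
Why: Tin-catalysed regioselective sulfonylation of the primary hydroxyl (stannylene acetal) followed by intramolecular Williamson (SN2) closure at C7 should give the terminal epoxide with C6 keeping its oxygen and configuration.

Step 7
Reactants: 11 (2R)-2-[(1S)-1-{[4-(benzyloxy)-3-methoxybenzyl]oxy}but-3-yn-1-yl]oxirane; 12 (4-bromophenoxy)(tert-butyl)dimethylsilane
Product: 14 (2R,3S)-3-{[4-(benzyloxy)-3-methoxybenzyl]oxy}-1-{4-[(tert-butyldimethylsilyl)oxy]phenyl}hex-5-yn-2-ol, via arylmagnesium bromide 13 (not isolated)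
Conditions: 12, Mg, THF, rt to 40 °C; then CuI (10 mol%), 11, THF, −40 to −10 °C (3 equiv of 13); aq. NH4Cl
Reagents that add atoms: none
Why: Copper-catalysed SN2 opening of a terminal epoxide by an aryl Grignard reagent occurs at the unsubstituted carbon C7 and leaves C6 untouched, and the excess reagent allows for any deprotonation of the alkyne C–H, whose magnesium acetylide is inert to the epoxide at low temperature and is reprotonated on work-up.

Step 8
Reactants: 14 (2R,3S)-3-{[4-(benzyloxy)-3-methoxybenzyl]oxy}-1-{4-[(tert-butyldimethylsilyl)oxy]phenyl}hex-5-yn-2-ol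
Product: 15 (2R,3S)-3-{[4-(benzyloxy)-3-methoxybenzyl]oxy}-2-[(tert-butyldimethylsilyl)oxy]-1-{4-[(tert-butyldimethylsilyl)oxy]phenyl}hex-5-yne
Conditions: TBSOTf, 2,6-lutidine, CH2Cl2, −78 to 0 °C
Reagents that add atoms: tert-butyldimethylsilyl trifluoromethanesulfonate, CC(C)(C)[Si](C)(C)OS(=O)(=O)C(F)(F)F
Why: O-Silylation of the hindered secondary alcohol with the silyl triflate and a hindered pyridine base masks the C6 hydroxyl, which would otherwise trap the oxocarbenium ion of step 10 as a benzylidene acetal.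

Step 9
Reactants: 15 (2R,3S)-3-{[4-(benzyloxy)-3-methoxybenzyl]oxy}-2-[(tert-butyldimethylsilyl)oxy]-1-{4-[(tert-butyldimethylsilyl)oxy]phenyl}hex-5-yne
Product: 16 (4S,5R)-4-{[4-(benzyloxy)-3-methoxybenzyl]oxy}-5-[(tert-butyldimethylsilyl)oxy]-6-{4-[(tert-butyldimethylsilyl)oxy]phenyl}hex-1-en-2-yl acetate
Conditions: [RuCl2(p-cymene)]2 (cat.), tri(2-furyl)phosphine (cat.), Na2CO3 (cat.), AcOH, toluene, 80 °C
Reagents that add atoms: acetic acid, CC(=O)O
Why: Ruthenium-catalysed Markovnikov hydro-acyloxylation of a terminal alkyne (carboxylate attack on the internal carbon of the metal-bound alkyne) tolerates silyl and alkoxybenzyl ethers and should give the 2-acetoxy-1-alkene.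

Step 10
Reactants: 16 (4S,5R)-4-{[4-(benzyloxy)-3-methoxybenzyl]oxy}-5-[(tert-butyldimethylsilyl)oxy]-6-{4-[(tert-butyldimethylsilyl)oxy]phenyl}hex-1-en-2-yl acetate
Product: 17 (2R,6S)-2-[4-(benzyloxy)-3-methoxyphenyl]-6-[(1R)-1-[(tert-butyldimethylsilyl)oxy]-2-{4-[(tert-butyldimethylsilyl)oxy]phenyl}ethyl]oxan-4-one
Conditions: DDQ (2 equiv), 2,6-dichloropyridine, 4 Å MS, ClCH2CH2Cl, rt
Reagents that add atoms: none
Why: DDQ should take an electron from the 3,4-dialkoxybenzene ring and then a hydrogen atom (net hydride) from the ether CH2, which is benzylic and α to O5, giving an (E)-aryl oxocarbenium ion (C1=O5+) paired with the hydroquinone anion; C2 of the enol acetate then adds to C1 and the acetyl group passes to the hydroquinone anion, unveiling the C3 ketone. The closest known reaction type is the DDQ-mediated oxidative C–H cleavage of 4-methoxybenzyl and 3,4-dimethoxybenzyl ethers with intramolecular enol acetate capture, an oxidatively triggered Prins-type cyclisation that gives cis-2,6-disubstituted tetrahydropyran-4-ones. The oxane closes in the 6-endo-trig mode with respect to the C1=O5+ bond through a chair transition state. The new stereocenter C1 is controlled by C5: with the C5 side chain equatorial and the (E)-geometry of the cation placing the aryl group equatorial as well, C1–C2 bond formation should give the 2,6-cis ring, C1 (R). The step needs oxidation of the vanillyl CH2 in preference to the C7 benzylic CH2, the O-benzyl CH2 and the C1–H of the product: the vanillyl CH2 is the only C–H that is both conjugated to the most electron-rich ring and α to an ether oxygen, the C7 and O-benzyl positions each lack one of these, and the product is shielded by the inductively withdrawing ketone and poorer overlap of its C1–H with the arene. Sieves and 2,6-dichloropyridine keep water and acid away, so the cation should not be hydrolysed to the aldehyde and the silyl ethers should stay in place.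

Step 11
Reactants: 17 (2R,6S)-2-[4-(benzyloxy)-3-methoxyphenyl]-6-[(1R)-1-[(tert-butyldimethylsilyl)oxy]-2-{4-[(tert-butyldimethylsilyl)oxy]phenyl}ethyl]oxan-4-one
Product: 18 (2R,4R,6S)-2-[4-(benzyloxy)-3-methoxyphenyl]-6-[(1R)-1-[(tert-butyldimethylsilyl)oxy]-2-{4-[(tert-butyldimethylsilyl)oxy]phenyl}ethyl]oxan-4-ol
Conditions: NaBH4, MeOH, −20 °C
Reagents that add atoms: none
Why: Borohydride reduction of the ketone, with the small hydride approaching axially on the chair that holds the C1 and C5 substituents equatorial, should give the equatorial C3 alcohol, (R), cis to both neighbours.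

Step 12
Reactants: 18 (2R,4R,6S)-2-[4-(benzyloxy)-3-methoxyphenyl]-6-[(1R)-1-[(tert-butyldimethylsilyl)oxy]-2-{4-[(tert-butyldimethylsilyl)oxy]phenyl}ethyl]oxan-4-ol
Product: 19 (2R,4R,6S)-2-[4-(benzyloxy)-3-methoxyphenyl]-6-[(1R)-1-hydroxy-2-(4-hydroxyphenyl)ethyl]oxan-4-ol
Conditions: Bu4NF, THF, 0 °C to rt
Reagents that add atoms: none
Why: Fluoride-induced desilylation, driven by Si–F bond formation, should cleave both the aryl and the secondary alkyl silyl ether without touching any stereocenter.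

Step 13
Reactants: 19 (2R,4R,6S)-2-[4-(benzyloxy)-3-methoxyphenyl]-6-[(1R)-1-hydroxy-2-(4-hydroxyphenyl)ethyl]oxan-4-ol
Product: 20 (2R,4R,6S)-2-(4-hydroxy-3-methoxyphenyl)-6-[(1R)-1-hydroxy-2-(4-hydroxyphenyl)ethyl]oxan-4-ol (CNP0116327.2)
Conditions: H2 (1 atm), Pd/C, EtOAc, rt
Reagents that add atoms: none
Why: Catalytic hydrogenolysis of an aryl benzyl ether under neutral conditions at atmospheric pressure is much faster than cleavage of the secondary, ring-bound benzylic C1–O5 bond, so stopping when the benzyl ether is consumed should leave the oxane intact.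

**Compound list**

1 | 1,2:5,6-di-O-isopropylidene-D-mannitol | CC1(C)OC[C@@H](O1)[C@@H](O)[C@H](O)[C@H]2COC(C)(C)O2 | starting material
2 | (4R)-2,2-dimethyl-1,3-dioxolane-4-carbaldehyde | O=C[C@H]1COC(C)(C)O1 | intermediate
3 | propargyl bromide | C#CCBr | starting material
4 | allenylzinc bromide (formed in the flask) | C=C=C[Zn]Br | intermediate
5 | (1S)-1-[(4R)-2,2-dimethyl-1,3-dioxolan-4-yl]but-3-yn-1-ol | C#CC[C@H](O)[C@H]1COC(C)(C)O1 | intermediate
6 | 4-(benzyloxy)-3-methoxybenzyl alcohol | COc1cc(CO)ccc1OCc1ccccc1 | starting material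
7 | 4-(benzyloxy)-3-methoxybenzyl chloride | COc1cc(CCl)ccc1OCc1ccccc1 | intermediate
8 | (4R)-4-[(1S)-1-{[4-(benzyloxy)-3-methoxybenzyl]oxy}but-3-yn-1-yl]-2,2-dimethyl-1,3-dioxolane | C#CC[C@H](OCc1ccc(OCc2ccccc2)c(OC)c1)[C@H]1COC(C)(C)O1 | intermediate
9 | (2R,3S)-3-{[4-(benzyloxy)-3-methoxybenzyl]oxy}hex-5-yne-1,2-diol | C#CC[C@H](OCc1ccc(OCc2ccccc2)c(OC)c1)[C@H](O)CO | intermediate
10 | (2R,3S)-3-{[4-(benzyloxy)-3-methoxybenzyl]oxy}-2-hydroxyhex-5-yn-1-yl 4-methylbenzenesulfonate (formed in the flask) | C#CC[C@H](OCc1ccc(OCc2ccccc2)c(OC)c1)[C@H](O)COS(=O)(=O)c1ccc(C)cc1 | intermediate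
11 | (2R)-2-[(1S)-1-{[4-(benzyloxy)-3-methoxybenzyl]oxy}but-3-yn-1-yl]oxirane | C#CC[C@H](OCc1ccc(OCc2ccccc2)c(OC)c1)[C@H]1CO1 | intermediate
12 | (4-bromophenoxy)(tert-butyl)dimethylsilane | CC(C)(C)[Si](C)(C)Oc1ccc(Br)cc1 | starting material
13 | {4-[(tert-butyldimethylsilyl)oxy]phenyl}magnesium bromide (formed in the flask) | CC(C)(C)[Si](C)(C)Oc1ccc([Mg]Br)cc1 | intermediate
14 | (2R,3S)-3-{[4-(benzyloxy)-3-methoxybenzyl]oxy}-1-{4-[(tert-butyldimethylsilyl)oxy]phenyl}hex-5-yn-2-ol | C#CC[C@H](OCc1ccc(OCc2ccccc2)c(OC)c1)[C@H](O)Cc1ccc(O[Si](C)(C)C(C)(C)C)cc1 | intermediate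
15 | (2R,3S)-3-{[4-(benzyloxy)-3-methoxybenzyl]oxy}-2-[(tert-butyldimethylsilyl)oxy]-1-{4-[(tert-butyldimethylsilyl)oxy]phenyl}hex-5-yne | C#CC[C@H](OCc1ccc(OCc2ccccc2)c(OC)c1)[C@H](O[Si](C)(C)C(C)(C)C)Cc1ccc(O[Si](C)(C)C(C)(C)C)cc1 | intermediate
16 | (4S,5R)-4-{[4-(benzyloxy)-3-methoxybenzyl]oxy}-5-[(tert-butyldimethylsilyl)oxy]-6-{4-[(tert-butyldimethylsilyl)oxy]phenyl}hex-1-en-2-yl acetate | C=C(OC(C)=O)C[C@H](OCc1ccc(OCc2ccccc2)c(OC)c1)[C@H](O[Si](C)(C)C(C)(C)C)Cc1ccc(O[Si](C)(C)C(C)(C)C)cc1 | intermediate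
17 | (2R,6S)-2-[4-(benzyloxy)-3-methoxyphenyl]-6-[(1R)-1-[(tert-butyldimethylsilyl)oxy]-2-{4-[(tert-butyldimethylsilyl)oxy]phenyl}ethyl]oxan-4-one | COc1cc([C@H]2CC(=O)C[C@@H]([C@H](O[Si](C)(C)C(C)(C)C)Cc3ccc(O[Si](C)(C)C(C)(C)C)cc3)O2)ccc1OCc1ccccc1 | intermediate
18 | (2R,4R,6S)-2-[4-(benzyloxy)-3-methoxyphenyl]-6-[(1R)-1-[(tert-butyldimethylsilyl)oxy]-2-{4-[(tert-butyldimethylsilyl)oxy]phenyl}ethyl]oxan-4-ol | COc1cc([C@H]2C[C@@H](O)C[C@@H]([C@H](O[Si](C)(C)C(C)(C)C)Cc3ccc(O[Si](C)(C)C(C)(C)C)cc3)O2)ccc1OCc1ccccc1 | intermediate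
19 | (2R,4R,6S)-2-[4-(benzyloxy)-3-methoxyphenyl]-6-[(1R)-1-hydroxy-2-(4-hydroxyphenyl)ethyl]oxan-4-ol | COc1cc([C@H]2C[C@@H](O)C[C@@H]([C@H](O)Cc3ccc(O)cc3)O2)ccc1OCc1ccccc1 | intermediate
20 | (2R,4R,6S)-2-(4-hydroxy-3-methoxyphenyl)-6-[(1R)-1-hydroxy-2-(4-hydroxyphenyl)ethyl]oxan-4-ol | COc1cc([C@H]2C[C@@H](O)C[C@@H]([C@H](O)Cc3ccc(O)cc3)O2)ccc1O | target

**Step count and risks**

Total step count: 13 (steps 1 to 13; step 3 is the only off-line step).
Longest linear sequence: 12 steps (1 → 2 → 5 → 8 → 9 → 11 → 14 → 15 → 16 → 17 → 18 → 19 → 20).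

Steps most likely to fail:

Step 10. What may go wrong: further oxidation of the product at its C1–H, or collapse of the oxocarbenium ion before the C1–C2 bond forms, with loss of the vanillyl group from O5. The fallback makes C1–C2 by acetylide addition and closes the ring at O5–C1 instead; it sets out from alkyne 15 and comes back at ketone 17. Alkyne 15 is deprotonated (n-BuLi, THF, −78 °C) and added to purchased 4-(benzyloxy)-3-methoxybenzaldehyde to give the propargylic alcohol F1 as both C1 epimers, which do not matter. Gold-catalysed Meyer–Schuster rearrangement ((Ph3P)AuNTf2 cat., MeOH additive, toluene, rt) should turn it into the (E)-enone F2. DDQ in CH2Cl2/pH 7 buffer, used here only to remove the vanillyl ether from O5, should give the hydroxy enone F3. Catalytic DBU in CH2Cl2 should then close the ring by 6-endo oxa-Michael addition of O5 to C1 under thermodynamic control, giving the 2,6-cis ketone 17.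

Step 7. What may go wrong: proton transfer from the terminal alkyne to the aryl Grignard reagent, which uses up the nucleophile and ties the copper up as an unreactive acetylide, so that the epoxide is opened slowly or by bromide. The fallback masks the acidic C–H; it sets out from epoxide 11 and comes back at 15. Epoxide 11 is C-silylated (LiN(SiMe3)2, Me3SiCl, THF, −78 °C) to the alkynylsilane epoxide F4. Opening with 13 under the CuI conditions of step 7 should give the alcohol F5, and TBSOTf/2,6-lutidine its silyl ether F6. Silver-catalysed protodesilylation of the alkynylsilane (AgNO3 cat., acetone/H2O, rt), which spares O-silyl ethers, should return 15.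

Step 9. What may go wrong: anti-Markovnikov addition through a ruthenium vinylidene, or stalling of the catalyst, so that the wrong enol ester regioisomer or none is formed. The fallback goes through the ketone; it sets out from alkyne 15 and comes back at enol acetate 16. Gold-catalysed Markovnikov hydration ((Ph3P)AuNTf2 cat., aqueous MeOH, 40 °C) should give the methyl ketone F7. Kinetic deprotonation at the methyl group (KN(SiMe3)2, THF, −78 °C) followed by O-acetylation of the enolate with Ac2O should give 16.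

**Further compounds**

F1 | step 10 | (5S,6R)-1-[4-(benzyloxy)-3-methoxyphenyl]-5-{[4-(benzyloxy)-3-methoxybenzyl]oxy}-6-[(tert-butyldimethylsilyl)oxy]-7-{4-[(tert-butyldimethylsilyl)oxy]phenyl}hept-2-yn-1-ol (both C1 epimers) | COc1cc(C(O)C#CC[C@H](OCc2ccc(OCc3ccccc3)c(OC)c2)[C@H](O[Si](C)(C)C(C)(C)C)Cc2ccc(O[Si](C)(C)C(C)(C)C)cc2)ccc1OCc1ccccc1
F2 | step 10 | (1E,5S,6R)-1-[4-(benzyloxy)-3-methoxyphenyl]-5-{[4-(benzyloxy)-3-methoxybenzyl]oxy}-6-[(tert-butyldimethylsilyl)oxy]-7-{4-[(tert-butyldimethylsilyl)oxy]phenyl}hept-1-en-3-one | COc1cc(/C=C/C(=O)C[C@H](OCc2ccc(OCc3ccccc3)c(OC)c2)[C@H](O[Si](C)(C)C(C)(C)C)Cc2ccc(O[Si](C)(C)C(C)(C)C)cc2)ccc1OCc1ccccc1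
F3 | step 10 | (1E,5S,6R)-1-[4-(benzyloxy)-3-methoxyphenyl]-6-[(tert-butyldimethylsilyl)oxy]-7-{4-[(tert-butyldimethylsilyl)oxy]phenyl}-5-hydroxyhept-1-en-3-one | COc1cc(/C=C/C(=O)C[C@H](O)[C@H](O[Si](C)(C)C(C)(C)C)Cc2ccc(O[Si](C)(C)C(C)(C)C)cc2)ccc1OCc1ccccc1
F4 | step 7 | (2R)-2-[(1S)-1-{[4-(benzyloxy)-3-methoxybenzyl]oxy}-4-(trimethylsilyl)but-3-yn-1-yl]oxirane | C[Si](C)(C)C#CC[C@H](OCc1ccc(OCc2ccccc2)c(OC)c1)[C@H]1CO1
F5 | step 7 | (2R,3S)-3-{[4-(benzyloxy)-3-methoxybenzyl]oxy}-1-{4-[(tert-butyldimethylsilyl)oxy]phenyl}-6-(trimethylsilyl)hex-5-yn-2-ol | C[Si](C)(C)C#CC[C@H](OCc1ccc(OCc2ccccc2)c(OC)c1)[C@H](O)Cc1ccc(O[Si](C)(C)C(C)(C)C)cc1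
F6 | step 7 | (2R,3S)-3-{[4-(benzyloxy)-3-methoxybenzyl]oxy}-2-[(tert-butyldimethylsilyl)oxy]-1-{4-[(tert-butyldimethylsilyl)oxy]phenyl}-6-(trimethylsilyl)hex-5-yne | C[Si](C)(C)C#CC[C@H](OCc1ccc(OCc2ccccc2)c(OC)c1)[C@H](O[Si](C)(C)C(C)(C)C)Cc1ccc(O[Si](C)(C)C(C)(C)C)cc1
F7 | step 9 | (4S,5R)-4-{[4-(benzyloxy)-3-methoxybenzyl]oxy}-5-[(tert-butyldimethylsilyl)oxy]-6-{4-[(tert-butyldimethylsilyl)oxy]phenyl}hexan-2-one | CC(=O)C[C@H](OCc1ccc(OCc2ccccc2)c(OC)c1)[C@H](O[Si](C)(C)C(C)(C)C)Cc1ccc(O[Si](C)(C)C(C)(C)C)cc1
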